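**Compound numbers used throughout:** 1 2-bromo-5-iodothiophene; 2 but-3-yn-1-ol; 3 bromothienyl butynol; 4 3-methylbutanoyl chloride; 5 ring A bromide ester; 6 thiophene-2-carbaldehyde; 7 bithiophene aldehyde; 8 bithiophene thenyl alcohol; 9 target.

## The problem

Target 9 is a 5,5'-disubstituted 2,2'-bithiophene in which ring A, the thiophene carrying the 4-acyloxybut-1-ynyl arm, is joined to ring B, the thiophene carrying the acyloxymethyl arm; both arms end in the same 3-methylbutanoate. The molecule has no stereocenter and no stereogenic double bond, so the task is one of connectivity and chemoselectivity only. Because the two arms differ in length and hybridisation, the bithiophene is unsymmetrical and is best made by joining two different monothiophenes, not by differentiating the ends of a preformed bithiophene. The most fragile group is the thenyl ester on ring B, whose C–O bond can ionise to a thienylmethyl cation stabilised by the whole bithiophene, so it should not meet acid, Lewis acids or hot polar media. The aryl alkyne is at risk from strong base (isomerisation towards an allene) and from palladium species that add across triple bonds. The aliphatic esters exclude hydroxide, alkoxide and strong hydride donors. The enabling feature is that the inter-ring bond joins two α-carbons next to sulfur and that ring B with its one-carbon substituent maps onto thiophene-2-carbaldehyde 6. In 6 the only free α C–H is C5–H, which the formyl group makes the most acidic on the ring, so ring B can enter by C–H arylation without prior metalation.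

## Retrosynthesis

**9 to 8 and 4.** The acyl C–O bond of the thenyl ester is cut first. This ester is the group least able to survive heat, acid or palladium, so it is put on in the last step from alcohol 8 and acid chloride 4. Cutting both esters at once would save one acylation but would leave a free homopropargylic alcohol in the palladium step (see the fourth paragraph). The forward reaction only has to be a buffered, cold acylation.

**8 to 7.** The hydroxymethyl group of 8 is traced back to the formyl group of 7. The aldehyde cannot ionise, it activates the neighbouring ring positions for the key step, and it makes ring B a purchasable compound. The forward reaction must reduce an aryl aldehyde without touching the aliphatic ester or the conjugated alkyne, which a borohydride at low temperature should do.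

**7 to 5 and 6 (key disconnection).** The bond between the α-carbon of ring A and the α-carbon of ring B is cut, giving the ring A bromide 5 and aldehyde 6.
- Against a cut at the alkyne–ring A bond: that cut would require a brominated bithiophene aldehyde, that is, a bithiophene already differentiated at its two ends.
- Against the same cut with an organometallic ring B: that would need a boron or tin derivative of 6, whereas the C–H arylation takes 6 as bought.
- Simplification: 7 falls into two monothiophenes of similar size, one of them commercial.
- Demands on the forward reaction: selectivity for C5–H of 6, and tolerance of the alkyne, the ester and the aldehyde.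

**5 to 3 and 4.** The ester C–O bond of the butynyl arm is cut, giving alcohol 3 and acid chloride 4. This acyl group is the target's own, so it costs no deprotection, and it also protects the alcohol. A free 4-arylbut-3-yn-1-ol next to divalent palladium could add its hydroxyl across the triple bond or act as a hydride source that debrominates the coupling partner. Acylating before the key step costs one operation compared with a late double acylation, and that price is accepted.

**3 to 1 and 2.** The bond between the alkyne carbon and ring A is cut by a Sonogashira coupling. Dihalide 1 is preferred to a thiophene with two identical halogens because the iodide reacts well before the bromide, so no statistical mono-coupling is needed and the bromide is kept for the key step. Both 1 and 2 are commercial.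

## Roads not taken

**Alternative 1:** Ring B is not introduced but built. The two C–S bonds of ring B are cut, which leads to the thienyl diyne 5-[5-(4-hydroxybut-1-yn-1-yl)thiophen-2-yl]penta-2,4-diyn-1-ol A1. In the forward sense Na2S·9H2O in basic dimethyl sulfoxide adds to the conjugated diyne of A1 and closes the thiophene by a 5-endo-dig cyclisation. The product of this key step is the diol 4-[5'-(hydroxymethyl)-[2,2'-bithiophen]-5-yl]but-3-yn-1-ol A2. Double acylation of A2 then gives 9.
- Merits: it follows the likely biogenesis of such bithiophenes, the regiochemistry of ring B is fixed by the diyne termini, and one acylation step serves both arms of A2.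
- Weak points: A1 has to be assembled by two successive alkyne couplings on ring A, including an unsymmetrical diyne synthesis. A1 carries three triple bonds that are prone to oligomerise. The basic sulfide medium meets the homopropargylic alkyne of ring A, which can isomerise or take up sulfide itself.
- Comparison: this road is better in that it needs no regioselective C–H functionalisation and no palladium in the ring-forming step. The chosen plan sets against it a shorter sequence (five steps against roughly seven), a commercial ring B, and no strongly basic, nucleophilic medium near the alkyne.

**Alternative 2:** The bond between the alkyne carbon and the adjacent CH2 is cut. The precursor is the dibromoalkene tert-butyl{[5'-(2,2-dibromoethenyl)-[2,2'-bithiophen]-5-yl]methoxy}dimethylsilane A3. Two equivalents of n-BuLi convert A3 into the lithium acetylide, which opens oxirane A4 with BF3·OEt2. The product of this key step is the alcohol 4-[5'-({[tert-butyl(dimethyl)silyl]oxy}methyl)-[2,2'-bithiophen]-5-yl]but-3-yn-1-ol A5. Desilylation of A5 and double acylation would follow.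
- Merits: the bithiophene core is in place from the start, no regiochemical question arises, and the alkyne of A5 is made at low temperature away from any palladium.
- Weak points: A3 requires a bithiophene differentiated at both ends and several functional-group steps before the key step. The silyl ether of A3 and A5 is pure protecting-group traffic, since both oxygens end with the same acyl group. BF3·OEt2 meets an ionisable thenyl ether. A4 is a toxic gas.
- Comparison: this road is safer for the alkyne than a hot palladium step. The chosen plan sets against it roughly half the step count and the absence of any protecting group that must be removed.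

**Alternative 3:** Ring B is again built, this time from a 1,4-diketone. The aldehyde partner is 4-(5-formylthiophen-2-yl)but-3-yn-1-yl 3-methylbutanoate A6 and the acceptor is the vinyl ketone 2-oxobut-3-en-1-yl 3-methylbutanoate A7. A thiazolium-derived carbene with Et3N adds the formyl carbon of A6 to the terminal alkene carbon of A7 in a Stetter reaction. The product of this key step is the diketone 4-{5-[5-(3-methylbutanoyloxy)-4-oxopentanoyl]thiophen-2-yl}but-3-yn-1-yl 3-methylbutanoate A8. A Paal–Knorr thionation of A8 with Lawesson's reagent would then close ring B and give 9 directly.
- Merits: it is convergent, metal-free in the ring B chemistry, and both esters are already present in A8.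
- Weak points: A7 is a polymerisation-prone vinyl ketone that must be prepared, and A6 needs a Sonogashira coupling and an acylation just as 5 does, so nothing is saved on ring A. The thionation of A8 runs hot with a Lewis-acidic phosphorus–sulfur reagent, so the thenyl ester would be formed under the very conditions it tolerates least. Furan formation and thionation of the ester carbonyls compete.
- Comparison: it is equal in convergence and better in avoiding C–H regioselectivity. The chosen plan sets against it a commercial partner in place of A7 and an endgame (borohydride, then cold acylation) that forms the thenyl ester under the mildest conditions of the route.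

Key step: step 3

## Route

Step 1
Reactants: 1 2-bromo-5-iodothiophene; 2 but-3-yn-1-ol
Product: 3 4-(5-bromothiophen-2-yl)but-3-yn-1-ol
Conditions: PdCl2(PPh3)2 (cat.), CuI (cat.), Et3N, THF, rt, degassed
Reagents that add atoms: none
Why: Sonogashira coupling; oxidative addition of zerovalent palladium to the C–I bond is much faster than to the C–Br bond at room temperature, so the bromide is kept for step 3.

Step 2
Reactants: 3 4-(5-bromothiophen-2-yl)but-3-yn-1-ol; 4 3-methylbutanoyl chloride
Product: 5 4-(5-bromothiophen-2-yl)but-3-yn-1-yl 3-methylbutanoate
Conditions: Et3N, DMAP (cat.), CH2Cl2, 0 °C to rt
Reagents that add atoms: none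
Why: DMAP-catalysed acylation of an unhindered primary alcohol with an acid chloride; the ester installed is the target's own and masks the hydroxyl for the palladium step.

Step 3
Reactants: 5 4-(5-bromothiophen-2-yl)but-3-yn-1-yl 3-methylbutanoate; 6 thiophene-2-carbaldehyde
Product: 7 4-(5'-formyl-[2,2'-bithiophen]-5-yl)but-3-yn-1-yl 3-methylbutanoate
Conditions: Pd(OAc)2 (cat.), KOAc, DMA, 130 °C, Ar; 6 in excess
Reagents that add atoms: none
Why: Pd(OAc)2 is reduced in situ to zerovalent palladium, which inserts into the C–Br bond of 5 to give a thienyl–Pd–Br species of divalent palladium, and bromide is exchanged for acetate. The bound acetate then removes the C5 proton of 6 while palladium bonds to C5 (concerted metalation–deprotonation through a six-membered transition state), and reductive elimination joins the two α-carbons and returns zerovalent palladium. The closest known reaction type is the carboxylate-assisted, phosphine-free direct C5 arylation of 2-substituted thiophenes with aryl and heteroaryl bromides in a hot amide solvent, for which 6 is a standard substrate. No ring closes and no stereocenter forms. The step needs regioselectivity for C5 over C3 and C4 of 6, and this is secured because C5–H is the α C–H next to sulfur, the most acidic and the one favoured in the metalation transition state, while C2 is blocked by the formyl group, which acidifies C5–H further. Self-coupling of 5 and over-arylation of 7 are not expected, because neither has a free α C–H. The alkyne should be spared because no CuI and no free hydroxyl are present and the excess of 6 should intercept the thienyl–Pd–Br species before it adds across a triple bond; the aldehyde cannot ionise as a thenyl ester could.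

Step 4
Reactants: 7 4-(5'-formyl-[2,2'-bithiophen]-5-yl)but-3-yn-1-yl 3-methylbutanoate
Product: 8 4-[5'-(hydroxymethyl)-[2,2'-bithiophen]-5-yl]but-3-yn-1-yl 3-methylbutanoate
Conditions: NaBH4, THF/MeOH, 0 °C; aq. NH4Cl
Reagents that add atoms: none
Why: Borohydride reduction of an aryl aldehyde; at 0 °C NaBH4 should leave the aliphatic ester and the conjugated alkyne untouched, and the buffered quench avoids acid at the new thenyl alcohol.

Step 5
Reactants: 8 4-[5'-(hydroxymethyl)-[2,2'-bithiophen]-5-yl]but-3-yn-1-yl 3-methylbutanoate; 4 3-methylbutanoyl chloride
Product: 9 4-(5'-{[(3-methylbutanoyl)oxy]methyl}-[2,2'-bithiophen]-5-yl)but-3-yn-1-yl 3-methylbutanoate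
Conditions: Et3N (excess), DMAP (cat.), CH2Cl2, 0 °C; chromatography on Et3N-deactivated silica
Reagents that add atoms: none
Why: DMAP-catalysed acylation of a primary alcohol; excess amine traps HCl so that the thenyl C–O bond is never exposed to acid, and the cold, short reaction forms the fragile ester last.

## Compound list

1 | 2-bromo-5-iodothiophene | Brc1ccc(I)s1 | starting material
2 | but-3-yn-1-ol | C#CCCO | starting material
3 | 4-(5-bromothiophen-2-yl)but-3-yn-1-ol | OCCC#Cc1ccc(Br)s1 | intermediate
4 | 3-methylbutanoyl chloride | CC(C)CC(Cl)=O | starting material
5 | 4-(5-bromothiophen-2-yl)but-3-yn-1-yl 3-methylbutanoate | CC(C)CC(=O)OCCC#Cc1ccc(Br)s1 | intermediate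
6 | thiophene-2-carbaldehyde | O=Cc1cccs1 | starting material
7 | 4-(5'-formyl-[2,2'-bithiophen]-5-yl)but-3-yn-1-yl 3-methylbutanoate | CC(C)CC(=O)OCCC#Cc1ccc(-c2ccc(C=O)s2)s1 | intermediate
8 | 4-[5'-(hydroxymethyl)-[2,2'-bithiophen]-5-yl]but-3-yn-1-yl 3-methylbutanoate | CC(C)CC(=O)OCCC#Cc1ccc(-c2ccc(CO)s2)s1 | intermediate
9 | 4-(5'-{[(3-methylbutanoyl)oxy]methyl}-[2,2'-bithiophen]-5-yl)but-3-yn-1-yl 3-methylbutanoate | CC(C)CC(=O)OCCC#Cc1ccc(-c2ccc(COC(=O)CC(C)C)s2)s1 | target

## Step count and risks

Total step count: 5. Longest linear sequence: 5 steps (1 to 9).

**Step 3 (key step).** The most likely failure is that the thienyl–Pd–Br species of divalent palladium adds across the aryl alkyne of a second molecule of 5 or 7 (carbopalladation and oligomerisation). Alternatively the catalyst may aggregate to inactive metal at 130 °C before the fairly electron-rich bromide has turned over. Reductive loss of bromine and minor arylation next to the formyl group are lesser risks. The fallback sets out from 5 and returns at 7. It replaces C–H activation with a Suzuki–Miyaura coupling of 5 with commercial (5-formylthiophen-2-yl)boronic acid (SMILES O=Cc1ccc(B(O)O)s1), using PdCl2(dppf) and K3PO4 in dioxane/water at about 70 °C. The same bond forms at a much lower temperature, where the alkyne is not at risk. This fallback makes no compound outside the compound list, hence the entry F0.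

**Step 5.** The risk is ionisation of the thenyl C–O bond during or after acylation. Adventitious HCl can turn the alcohol into the thenyl chloride or start oligomerisation through the thienylmethyl cation, and the product can decompose on acidic silica. The fallback sets out from 8 and returns at 9. It activates the alcohol instead of the acid: a Mitsunobu esterification with 3-methylbutanoic acid (SMILES CC(C)CC(=O)O), PPh3 and DIAD in THF at 0 °C. The medium stays neutral and no acid chloride or HCl is present. This fallback also makes no compound outside the compound list, hence the entry F0.

**Step 4.** The risk is erosion of the butynyl ester during the reduction, by methoxide formed from NaBH4 in methanol (transesterification) or by slow hydride attack if the reaction is left too long. The fallback sets out from 7 and returns at 9, and it gives up the ester deliberately. NaBH4 reduction is followed in the same methanolic solution by K2CO3, which removes the acyl group and gives the diol 4-[5'-(hydroxymethyl)-[2,2'-bithiophen]-5-yl]but-3-yn-1-ol F1. F1 is then acylated on both hydroxyls with an excess of 4, Et3N and DMAP in CH2Cl2 at 0 °C to give 9.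

**Step 1.** The risks are incomplete discrimination between the two halogens (coupling also at C–Br, giving a dialkynyl thiophene) and CuI-mediated oxidative dimerisation of 2 if oxygen is not excluded. The fallback sets out from 2 and returns at 5, and it removes the selectivity question. Commercial 2-iodothiophene (SMILES Ic1cccs1) is coupled with 2 under the same Sonogashira conditions to give 4-(thiophen-2-yl)but-3-yn-1-ol F2. F2 is acylated with 4 to give 4-(thiophen-2-yl)but-3-yn-1-yl 3-methylbutanoate F3. The free α-position of F3 is then brominated with NBS in DMF at 0 °C in the dark to give 5.

## Further compounds

F0 | step 3 | none | none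
F0 | step 5 | none | none
F1 | step 4 | 4-[5'-(hydroxymethyl)-[2,2'-bithiophen]-5-yl]but-3-yn-1-ol | OCCC#Cc1ccc(-c2ccc(CO)s2)s1
F2 | step 1 | 4-(thiophen-2-yl)but-3-yn-1-ol | OCCC#Cc1cccs1
F3 | step 1 | 4-(thiophen-2-yl)but-3-yn-1-yl 3-methylbutanoate | CC(C)CC(=O)OCCC#Cc1cccs1
A1 | alternative 1 | 5-[5-(4-hydroxybut-1-yn-1-yl)thiophen-2-yl]penta-2,4-diyn-1-ol | OCC#CC#Cc1ccc(C#CCCO)s1
A2 | alternative 1 | 4-[5'-(hydroxymethyl)-[2,2'-bithiophen]-5-yl]but-3-yn-1-ol | OCCC#Cc1ccc(-c2ccc(CO)s2)s1
A3 | alternative 2 | tert-butyl{[5'-(2,2-dibromoethenyl)-[2,2'-bithiophen]-5-yl]methoxy}dimethylsilane | CC(C)(C)[Si](C)(C)OCc1ccc(-c2ccc(C=C(Br)Br)s2)s1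
A4 | alternative 2 | oxirane | C1CO1
A5 | alternative 2 | 4-[5'-({[tert-butyl(dimethyl)silyl]oxy}methyl)-[2,2'-bithiophen]-5-yl]but-3-yn-1-ol | CC(C)(C)[Si](C)(C)OCc1ccc(-c2ccc(C#CCCO)s2)s1
A6 | alternative 3 | 4-(5-formylthiophen-2-yl)but-3-yn-1-yl 3-methylbutanoate | CC(C)CC(=O)OCCC#Cc1ccc(C=O)s1
A7 | alternative 3 | 2-oxobut-3-en-1-yl 3-methylbutanoate | C=CC(=O)COC(=O)CC(C)C
A8 | alternative 3 | 4-{5-[5-(3-methylbutanoyloxy)-4-oxopentanoyl]thiophen-2-yl}but-3-yn-1-yl 3-methylbutanoate | CC(C)CC(=O)OCCC#Cc1ccc(C(=O)CCC(=O)COC(=O)CC(C)C)s1
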